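**Assumption:** the SMILES has no stereocentre. Each ring is symmetric about its O–C1···C4 axis, so no atropisomers are possible. Apteniol E is therefore achiral, the "single enantiomer" requirement is met trivially, and no step needs stereocontrol.

## Retrosynthetic overview
1. The obvious Ullmann/SNAr/Chan–Lam aryl–O coupling of two syringyl halves (tetra-ortho-substituted, both partners electron-rich) is avoided.
2. Both propanoic acid chains go on last and in both directions at once. The diacid comes from the diester, which comes from a twofold Rh 1,4-addition to methyl acrylate, preceded by a twofold sterically controlled Ir C–H borylation of bis(2,6-dimethoxyphenyl) ether.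
3. Key step: the second arene is made de novo. I2/MeOH oxidative aromatisation of a 2-aryloxycyclohexane-1,3-dione creates that ring and its two OMe groups together.
4. The hindered C–O bond is formed at an sp3 carbon, by Rh(II)-carbenoid O–H insertion of syringol into 2-diazocyclohexane-1,3-dione.
5. Ring order: ring A is bought as syringol. Ring B is bought as cyclohexane-1,3-dione and aromatised in step 3. No other rings are formed.

## Route

**Step 1**
Reactants: 1 cyclohexane-1,3-dione; 2 4-acetamidobenzenesulfonyl azide (p-ABSA)
Product: 3 2-diazocyclohexane-1,3-dione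
Conditions: p-ABSA (1.05 equiv), Et3N (1.5 equiv), MeCN, 0 °C to rt
Reagents that add atoms: p-ABSA (2), CC(=O)Nc1ccc(cc1)S(=O)(=O)N=[N+]=[N-]
Why: Regitz diazo transfer onto the acidic C2 of a cyclic 1,3-diketone is routine and high-yielding, and no stereocentre is formed.

**Step 2**
Reactants: 3 2-diazocyclohexane-1,3-dione; 4 2,6-dimethoxyphenol (syringol)
Product: 5 2-(2,6-dimethoxyphenoxy)cyclohexane-1,3-dione (mainly its enol, 2-aryloxy-3-hydroxycyclohex-2-enone)
Conditions: Rh2(OAc)4 (1 mol %), 4 (2.5 equiv), PhF, reflux, 3 added by syringe pump over 4 h; 5 separated from excess 4 by NaHCO3 extraction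
Reagents that add atoms: 2,6-dimethoxyphenol (4), COc1cccc(OC)c1O
Why: In this Rh(II)-carbenoid O–H insertion, the electrophilic acceptor/acceptor carbenoid is captured by the phenol oxygen (oxonium ylide, then proton transfer) faster than by the arene C–H, so the hindered C–O bond forms at an uncrowded sp3 carbon, and C2 of 5 is not stereogenic.

**Step 3**
Reactants: 5 2-(2,6-dimethoxyphenoxy)cyclohexane-1,3-dione; 6 methanol; 7 methyl iodide
Product: 8 bis(2,6-dimethoxyphenyl) ether (2,2',6,6'-tetramethoxydiphenyl ether)
Conditions: I2 (2.2 equiv), MeOH, reflux, then aq Na2S2O3; crude material treated with MeI, K2CO3, acetone, reflux (telescoped)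
Reagents that add atoms: methanol (6), CO; methyl iodide (7), CI (needed only for material that stops at the monomethyl ether phenol)
Why: In this iodine–methanol oxidative aromatisation, HI-catalysed methyl enol ether formation, α-iodination and loss of HI turn the dione ring into a resorcinol dimethyl ether, while any 3-methoxy-2-aryloxyphenol is converged by Williamson methylation and the existing anisole ring is inert to I2 without an added oxidant.

**Step 4**
Reactants: 8 bis(2,6-dimethoxyphenyl) ether; 9 bis(pinacolato)diboron
Product: 10 bis[2,6-dimethoxy-4-(4,4,5,5-tetramethyl-1,3,2-dioxaborolan-2-yl)phenyl] ether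
Conditions: [Ir(OMe)(cod)]2 (2.5 mol %), dtbpy (5 mol %), B2pin2 (2.2 equiv), THF, 80 °C (sealed)
Reagents that add atoms: B2pin2 (9), CC1(C)OB(OC1(C)C)B1OC(C)(C)C(C)(C)O1
Why: Hartwig–Miyaura–Ishiyama C–H borylation is sterically controlled, so each 1,2,3-trisubstituted ring reacts only at C4–H, the one C–H with no ortho substituent, which is the opposite of SEAr selectivity (C3), and over-borylation is blocked.

**Step 5**
Reactants: 10 bis-boronate; 11 methyl acrylate
Product: 12 dimethyl 3,3'-[oxybis(3,5-dimethoxy-4,1-phenylene)]dipropanoate
Conditions: [Rh(cod)Cl]2 (3 mol %), K3PO4 (3 equiv), methyl acrylate (4 equiv), dioxane/H2O 10:1, 60 °C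
Reagents that add atoms: methyl acrylate (11), C=CC(=O)OC
Why: In this twofold Rh(I)-catalysed 1,4-addition (Hayashi–Miyaura type, achiral), B-to-Rh transmetalation, acrylate insertion and hydrolysis of the oxa-π-allyl rhodium enolate in the aqueous medium give the saturated ester directly, and the boron sites have no ortho substituents so protodeboronation should be slow.

**Step 6**
Reactants: 12 dimethyl ester; 13 lithium hydroxide (aqueous)
Product: 14 Apteniol E, 3,3'-[oxybis(3,5-dimethoxy-4,1-phenylene)]dipropanoic acid
Conditions: LiOH·H2O (6 equiv), THF/MeOH/H2O 3:1:1, rt; then 1 M HCl to pH 2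
Reagents that add atoms: lithium hydroxide/water (13), [Li+].[OH-] / O
Why: BAc2 saponification of two unhindered methyl esters leaves the aryl methyl ethers and the diaryl ether untouched.

## Compound list
1 | cyclohexane-1,3-dione | O=C1CCCC(=O)C1 | starting material
2 | 4-acetamidobenzenesulfonyl azide | CC(=O)Nc1ccc(cc1)S(=O)(=O)N=[N+]=[N-] | starting material (reagent)
3 | 2-diazocyclohexane-1,3-dione | [N-]=[N+]=C1C(=O)CCCC1=O | intermediate
4 | 2,6-dimethoxyphenol (syringol) | COc1cccc(OC)c1O | starting material
5 | 2-(2,6-dimethoxyphenoxy)cyclohexane-1,3-dione | COc1cccc(OC)c1OC1C(=O)CCCC1=O | intermediate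
6 | methanol | CO | starting material (reagent)
7 | methyl iodide | CI | starting material (reagent)
8 | bis(2,6-dimethoxyphenyl) ether | COc1cccc(OC)c1Oc1c(OC)cccc1OC | intermediate
9 | bis(pinacolato)diboron | CC1(C)OB(OC1(C)C)B1OC(C)(C)C(C)(C)O1 | starting material (reagent)
10 | bis[2,6-dimethoxy-4-(pinacolboryl)phenyl] ether | COc1cc(B2OC(C)(C)C(C)(C)O2)cc(OC)c1Oc1c(OC)cc(B2OC(C)(C)C(C)(C)O2)cc1OC | intermediate
11 | methyl acrylate | C=CC(=O)OC | starting material
12 | dimethyl 3,3'-[oxybis(3,5-dimethoxy-4,1-phenylene)]dipropanoate | COc1cc(CCC(=O)OC)cc(OC)c1Oc1c(OC)cc(CCC(=O)OC)cc1OC | intermediate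
13 | lithium hydroxide | [Li+].[OH-] | starting material (reagent)
14 | Apteniol E (achiral, C22H26O9) | COc1cc(CCC(=O)O)cc(OC)c1Oc1c(OC)cc(CCC(=O)O)cc1OC | target

## Totals
Total steps: 6 (step 3 is a two-operation telescope).
Longest linear sequence: 6 (1 → 3 → 5 → 8 → 10 → 12 → 14).

## Three steps most likely to fail

1. **Step 2, O–H insertion.** The risks are para C–H functionalisation of syringol, methoxy-oxonium ylide pathways, Wolff ring contraction, and further insertion into the enol O–H of 5.
   Fallback: drop carbene chemistry. Alkylate syringol with methyl 6-bromo-5-oxohexanoate (K2CO3, Williamson SN2). Then close ring B by KOtBu-mediated intramolecular Claisen (Dieckmann-type) condensation of ArOCH2C(O)(CH2)3CO2Me, which gives the same dione 5.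

2. **Step 3, I2/MeOH aromatisation.** The risks are stalling at the vinylogous ester next to the bulky aryloxy group, and stray ring iodination.
   Fallback: switch to stepwise dehydrogenation. Form the 3-methoxy enone (MeOH, TsOH). Aromatise it by LDA/PhSeCl then H2O2 (selenoxide elimination), or by Pd(TFA)2/DMSO/O2 aerobic dehydrogenation, to 3-methoxy-2-aryloxyphenol. Then O-methylate to 8.

3. **Step 5, twofold Rh 1,4-addition.** The risks are β-hydride elimination giving Heck-type cinnamates, and incomplete second addition.
   Fallback: change the C–C bond logic. Convert 10 to the 4,4'-dibromide (CuBr2, MeOH/H2O). Run a double Mizoroki–Heck reaction with methyl acrylate under Pd(0), then hydrogenate (H2, Pd/C) to 12. The same hydrogenation also converges any cinnamate by-product from the Rh reaction.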